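The indenone five-membered ring (C1, C2, C3, C3a, C7a) is closed last, between two fully functionalised halves. A protected benzophenone supplies C3, C3a and C7a; an aryl ynol ether, used as an arylketene equivalent, supplies C1 and C2 and already carries the diaryl ether (built by a depside Smiles rearrangement). One rhodium-catalysed, ketone-directed C–H activation/alkyne carbocyclisation forms the C7a–C1 and C2–C3 bonds, and acid work-up unmasks the C1 carbonyl. The step exploits two features: C7a–H is the only hydrogen ortho to the benzophenone carbonyl (all other ortho positions bear oxygen), and the oxygen-polarised alkyne inserts with its ethoxy-bearing carbon on the arene.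

Key step: step 9

Remark: the target has no stereocentre and its aryl axes are taken as freely rotating, so nothing stereochemical has to be set; compounds 1, 3, 7 and 8 are taken as commercial; ring A is the methoxy-bearing ring of the diaryl ether and ring B its benzoate ring.

Step 1
Reactants: 1 orcinol (5-methylbenzene-1,3-diol)
Product: 2 1,3-bis(methoxymethoxy)-5-methylbenzene
Conditions: MOMCl (2.5 equiv), i-Pr2NEt, CH2Cl2, 0 °C to rt
Reagents that add atoms: chloromethyl methyl ether (MOMCl), COCCl
Why: O-alkylation of both phenols by the reactive α-chloro ether (Williamson-type) installs MOM groups that later direct the lithiation and are removed together in the last step.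

Step 2
Reactants: 3 methyl 2-hydroxy-4-methoxybenzoate
Product: 4 methyl 4-methoxy-2-(methoxymethoxy)benzoate
Conditions: NaH, DMF, 0 °C; then MOMCl, 0 °C to rt
Reagents that add atoms: chloromethyl methyl ether (MOMCl), COCCl
Why: the hydrogen-bonded salicylate phenol is deprotonated irreversibly by NaH and the sodium phenoxide is alkylated by MOMCl (Williamson ether synthesis).

Step 3
Reactants: 2 1,3-bis(methoxymethoxy)-5-methylbenzene; 4 methyl 4-methoxy-2-(methoxymethoxy)benzoate
Product: 6 [2,6-bis(methoxymethoxy)-4-methylphenyl][4-methoxy-2-(methoxymethoxy)phenyl]methanone, via aryllithium 5 (not isolated)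
Conditions: 2, n-BuLi (1.1 equiv), THF, 0 °C, 1 h; then 4, −78 °C to 0 °C; aq. NH4Cl
Reagents that add atoms: none
Why: directed ortho-metalation between the two cooperating OMOM groups followed by nucleophilic acyl substitution on the ester should stop at the ketone, because its carbonyl is shielded by three ortho alkoxy groups against a second addition of the hindered aryllithium.

Step 4
Reactants: 7 2,6-dihydroxy-4-methylbenzoic acid; 8 3-bromo-2-hydroxy-5-methoxybenzaldehyde
Product: 9 2-bromo-6-formyl-4-methoxyphenyl 2,6-dihydroxy-4-methylbenzoate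
Conditions: TFAA, toluene, 0 °C to rt; aq. NaHCO3 work-up
Reagents that add atoms: none
Why: mixed-anhydride esterification (the standard depside synthesis) should acylate the phenol of 8, the two ortho hydroxyls of the acid being hydrogen-bonded to the carbonyl and poorly nucleophilic.

Step 5
Reactants: 9 2-bromo-6-formyl-4-methoxyphenyl 2,6-dihydroxy-4-methylbenzoate
Product: 11 methyl 2-(2-bromo-6-formyl-4-methoxyphenoxy)-6-hydroxy-4-methylbenzoate, via potassium carboxylate 10 (not isolated)
Conditions: K2CO3 (1.05 equiv), DMSO, rt; then MeI (1.2 equiv), rt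
Reagents that add atoms: iodomethane (MeI), CI
Why: Smiles rearrangement, in which the ring B phenoxide attacks the ipso carbon of ring A (activated by the ortho formyl group and the ortho bromine) through a six-membered spiro Meisenheimer adduct and expels the carboxylate; the two hydroxyls of 9 are equivalent so one ether results, and the carboxylate is then the only good nucleophile for MeI.

Step 6
Reactants: 11 methyl 2-(2-bromo-6-formyl-4-methoxyphenoxy)-6-hydroxy-4-methylbenzoate
Product: 13 methyl 2-(2-bromo-6-hydroxy-4-methoxyphenoxy)-6-hydroxy-4-methylbenzoate, via aryl formate 12 (not isolated)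
Conditions: mCPBA, CH2Cl2, 0 °C to rt; then K2CO3 (cat.), MeOH, 0 °C
Reagents that add atoms: 3-chloroperbenzoic acid (mCPBA), OOC(=O)c1cccc(Cl)c1
Why: Dakin-type Baeyer–Villiger oxidation, in which the aryl group (made migration-prone by the ortho aryloxy donor) shifts to oxygen to give the formate, which cold methanolysis cleaves to the phenol.

Step 7
Reactants: 13 methyl 2-(2-bromo-6-hydroxy-4-methoxyphenoxy)-6-hydroxy-4-methylbenzoate
Product: 14 methyl 2-[2-bromo-4-methoxy-6-(methoxymethoxy)phenoxy]-6-(methoxymethoxy)-4-methylbenzoate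
Conditions: MOMCl (4 equiv), i-Pr2NEt, n-Bu4NI (cat.), CH2Cl2, 0 °C to 40 °C
Reagents that add atoms: chloromethyl methyl ether (MOMCl), COCCl
Why: both phenols are alkylated by the α-chloro ether under a mild amine base, which avoids a free phenoxide on ring A that could lactonise onto the neighbouring methyl ester.

Step 8
Reactants: 14 methyl 2-[2-bromo-4-methoxy-6-(methoxymethoxy)phenoxy]-6-(methoxymethoxy)-4-methylbenzoate
Product: 15 methyl 2-[2-(ethoxyethynyl)-4-methoxy-6-(methoxymethoxy)phenoxy]-6-(methoxymethoxy)-4-methylbenzoate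
Conditions: ethoxyacetylene, n-BuLi, THF, −78 °C; ZnCl2, −78 °C to 0 °C; then 14, Pd(OAc)2 (5 mol%), XPhos (10 mol%), THF, 45 °C; Et3N-deactivated silica
Reagents that add atoms: ethoxyacetylene (ethyl ethynyl ether), CCOC#C
Why: Negishi coupling, in which the alkynylzinc chloride transmetalates to the arylpalladium bromide formed by oxidative addition of 14 to zerovalent palladium (generated in the flask), a known way to aryl ynol ethers that leaves the hindered ester untouched.

Step 9
Reactants: 6 [2,6-bis(methoxymethoxy)-4-methylphenyl][4-methoxy-2-(methoxymethoxy)phenyl]methanone; 15 methyl 2-[2-(ethoxyethynyl)-4-methoxy-6-(methoxymethoxy)phenoxy]-6-(methoxymethoxy)-4-methylbenzoate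
Product: 17 methyl 2-[2-[3-[2,6-bis(methoxymethoxy)-4-methylphenyl]-6-methoxy-4-(methoxymethoxy)-1-oxo-1H-inden-2-yl]-4-methoxy-6-(methoxymethoxy)phenoxy]-6-(methoxymethoxy)-4-methylbenzoate, via ethoxyindenol 16 (not isolated)
Conditions: 15 (1.5 equiv), [Cp*Rh(MeCN)3](SbF6)2 (5 mol%), Cu(OAc)2 (20 mol%), 1,2-dichloroethane, 80 °C; then 1 M aq. HCl, THF, 0 °C
Reagents that add atoms: water, O
Why: Proposed new method: the cationic Cp*Rh catalyst (trivalent rhodium) binds the ketone oxygen of 6 and acetate-assisted metalation cleaves the C–H bond at the future C7a to give a five-membered rhodacycle, ynol ether 15 then inserts into the Rh–aryl bond with the aryl group going to the ethoxy-bearing carbon (C7a–C1 bond) and rhodium to the aryl-bearing carbon, and this alkenyl–rhodium adds to the bound ketone carbon (C2–C3 bond) before protonolysis by acetic acid releases indenol 16 and the catalyst without change of oxidation state. The closest known reaction type is the rhodium-catalysed, ketone-directed C–H activation/carbocyclisation of aryl ketones with internal alkynes to 1H-inden-1-ols; an ynol ether as the alkyne partner, which turns the indenol into an indenone on acid work-up, is the untested part. The one ring closed is the five-membered carbocycle, formed by intramolecular 1,2-addition of the alkenyl–metal carbon to the ketone (5-exo-trig onto C=O). No stereocentre survives, because the carbinol centre of 16 is lost when acid ionises the tertiary, doubly benzylic alcohol (or hydrolyses the enol ether), water adds at C1 and ethanol leaves to give the C1 carbonyl. Site selectivity is secured because C7a–H is the only C–H ortho to the carbonyl of 6 (the other three ortho positions carry OMOM) and 15 has no directing group with a free ortho C–H, and the regiochemistry of insertion is secured because the oxygen-polarised alkyne places rhodium on its electron-rich, aryl-substituted carbon, the same sense as for aryl alkyl alkynes. The temperature is held at or below 80 °C so that 15 should not lose ethylene to give the ketene.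

Step 10
Reactants: 17 methyl 2-[2-[3-[2,6-bis(methoxymethoxy)-4-methylphenyl]-6-methoxy-4-(methoxymethoxy)-1-oxo-1H-inden-2-yl]-4-methoxy-6-(methoxymethoxy)phenoxy]-6-(methoxymethoxy)-4-methylbenzoate
Product: 18 ascomindone B, methyl 2-[2-[3-(2,6-dihydroxy-4-methylphenyl)-4-hydroxy-6-methoxy-1-oxo-1H-inden-2-yl]-6-hydroxy-4-methoxyphenoxy]-6-hydroxy-4-methylbenzoate
Conditions: HCl (1.25 M in MeOH), THF, 40 °C
Reagents that add atoms: none
Why: acid-catalysed acetal exchange should remove all five MOM groups as dimethoxymethane, while the methyl ester, the two aryl methyl ethers and the tetrasubstituted enone are inert to methanolic HCl.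

Compound list
1 | orcinol (5-methylbenzene-1,3-diol) | Cc1cc(O)cc(O)c1 | starting material
2 | 1,3-bis(methoxymethoxy)-5-methylbenzene | Cc1cc(OCOC)cc(OCOC)c1 | intermediate
3 | methyl 2-hydroxy-4-methoxybenzoate | COC(=O)c1ccc(OC)cc1O | starting material
4 | methyl 4-methoxy-2-(methoxymethoxy)benzoate | COC(=O)c1ccc(OC)cc1OCOC | intermediate
5 | [2,6-bis(methoxymethoxy)-4-methylphenyl]lithium | [Li]c1c(OCOC)cc(C)cc1OCOC | intermediate
6 | [2,6-bis(methoxymethoxy)-4-methylphenyl][4-methoxy-2-(methoxymethoxy)phenyl]methanone | O=C(c1ccc(OC)cc1OCOC)c1c(OCOC)cc(C)cc1OCOC | intermediate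
7 | 2,6-dihydroxy-4-methylbenzoic acid | Cc1cc(O)c(C(=O)O)c(O)c1 | starting material
8 | 3-bromo-2-hydroxy-5-methoxybenzaldehyde | COc1cc(Br)c(O)c(C=O)c1 | starting material
9 | 2-bromo-6-formyl-4-methoxyphenyl 2,6-dihydroxy-4-methylbenzoate | Cc1cc(O)c(C(=O)Oc2c(Br)cc(OC)cc2C=O)c(O)c1 | intermediate
10 | potassium 2-(2-bromo-6-formyl-4-methoxyphenoxy)-6-hydroxy-4-methylbenzoate | Cc1cc(O)c(C(=O)[O-])c(Oc2c(Br)cc(OC)cc2C=O)c1.[K+] | intermediate
11 | methyl 2-(2-bromo-6-formyl-4-methoxyphenoxy)-6-hydroxy-4-methylbenzoate | COC(=O)c1c(O)cc(C)cc1Oc1c(Br)cc(OC)cc1C=O | intermediate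
12 | methyl 2-[2-bromo-6-(formyloxy)-4-methoxyphenoxy]-6-hydroxy-4-methylbenzoate | COC(=O)c1c(O)cc(C)cc1Oc1c(Br)cc(OC)cc1OC=O | intermediate
13 | methyl 2-(2-bromo-6-hydroxy-4-methoxyphenoxy)-6-hydroxy-4-methylbenzoate | COC(=O)c1c(O)cc(C)cc1Oc1c(Br)cc(OC)cc1O | intermediate
14 | methyl 2-[2-bromo-4-methoxy-6-(methoxymethoxy)phenoxy]-6-(methoxymethoxy)-4-methylbenzoate | COC(=O)c1c(OCOC)cc(C)cc1Oc1c(Br)cc(OC)cc1OCOC | intermediate
15 | methyl 2-[2-(ethoxyethynyl)-4-methoxy-6-(methoxymethoxy)phenoxy]-6-(methoxymethoxy)-4-methylbenzoate | COC(=O)c1c(OCOC)cc(C)cc1Oc1c(C#COCC)cc(OC)cc1OCOC | intermediate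
16 | methyl 2-[2-[1-[2,6-bis(methoxymethoxy)-4-methylphenyl]-3-ethoxy-1-hydroxy-5-methoxy-7-(methoxymethoxy)-1H-inden-2-yl]-4-methoxy-6-(methoxymethoxy)phenoxy]-6-(methoxymethoxy)-4-methylbenzoate (racemic carbinol) | CCOC1=C(c2cc(OC)cc(OCOC)c2Oc2cc(C)cc(OCOC)c2C(=O)OC)C(O)(c2c(OCOC)cc(C)cc2OCOC)c2c(OCOC)cc(OC)cc21 | intermediate
17 | methyl 2-[2-[3-[2,6-bis(methoxymethoxy)-4-methylphenyl]-6-methoxy-4-(methoxymethoxy)-1-oxo-1H-inden-2-yl]-4-methoxy-6-(methoxymethoxy)phenoxy]-6-(methoxymethoxy)-4-methylbenzoate | COC(=O)c1c(OCOC)cc(C)cc1Oc1c(OCOC)cc(OC)cc1C1=C(c2c(OCOC)cc(C)cc2OCOC)c2c(OCOC)cc(OC)cc2C1=O | intermediate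
18 | ascomindone B | COC(=O)c1c(O)cc(C)cc1Oc1c(O)cc(OC)cc1C1=C(c2c(O)cc(C)cc2O)c2c(O)cc(OC)cc2C1=O | target

Total step count: 10. Longest linear sequence: 7 steps (steps 4 to 10).

Steps most likely to fail

Step 9 (proposed new method). The cationic rhodium complex may act as a Lewis acid on the ynol ether (hydration, oligomerisation or a [2+2] reaction with the ketone) before C–H metalation; metalation may be slow because the crowded carbonyl is twisted out of the ring plane; and the addition of the alkenyl–rhodium to the ketone may stall at the congested carbinol carbon. The fallback builds the same ring by known steps and sets out from 2 and 14. Commercial 2-bromo-6-hydroxy-4-methoxybenzaldehyde is converted (MOMCl, i-Pr2NEt) into 2-bromo-4-methoxy-6-(methoxymethoxy)benzaldehyde F1; aryllithium 5 from 2 adds to it at −78 °C to give the bromo carbinol F2; Negishi coupling with ethynylzinc bromide (Pd(PPh3)4, THF) gives the ethynyl carbinol F3; and copper-free Sonogashira coupling of F3 with bromide 14 (PdCl2(MeCN)2, XPhos, Cs2CO3, MeCN, 80 °C) gives the diarylalkyne F4, which already holds the C7a–C1 bond. Base-mediated 5-exo-dig addition of the benzylic alkoxide to the alkyne (KOt-Bu, THF) should give the (Z)-1-arylidene-1,3-dihydroisobenzofuran F5, whose enol ether is hydrolysed (oxalic acid, wet THF) to the hydroxy ketone F6 (in equilibrium with its lactol). Dess–Martin periodinane oxidises the carbinol to the 1,2-diacylbenzene F7, and intramolecular aldol condensation (K2CO3, MeOH) closes the C2–C3 bond and comes back to the route at 17.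

Step 5. The para methoxy group makes the ipso carbon of ring A electron-rich, so the intramolecular substitution may be slower than cleavage of the activated aryl ester by traces of hydroxide or by acyl transfer between molecules; the hindered esterification of step 4 is a related weak point. The fallback sets out from 8 and bypasses steps 4 and 5. Deoxyfluorination of the phenol (N,N'-bis(2,6-diisopropylphenyl)-2-chloroimidazolium chloride, CsF, toluene, 110 °C) gives 3-bromo-2-fluoro-5-methoxybenzaldehyde F8. Intermolecular SNAr of F8 with commercial methyl 2,6-dihydroxy-4-methylbenzoate (used in excess; K2CO3, DMF, 80 °C), activated by the ortho formyl group, comes back to the route at 11.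

Step 8. Oxidative addition of the hindered, electron-rich bromide may be slow, and the ynol ether may be protonated and hydrated to the arylacetate during work-up and chromatography. The fallback sets out from 14 and changes the way the oxygen is put on the alkyne. Negishi coupling with ethynylzinc bromide gives the terminal alkyne F9. Deprotonation (LiHMDS, THF, −78 °C), oxidation of the lithium acetylide with lithium tert-butyl peroxide to the lithium ynolate and O-silylation with TIPSOTf give the more robust siloxyalkyne F10. F10 replaces 15 in step 9; the siloxyindenol F11 formed there loses triisopropylsilanol on the same acid work-up, and the route is rejoined at 17.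

Further compounds
F1 | step 9 | 2-bromo-4-methoxy-6-(methoxymethoxy)benzaldehyde | O=Cc1c(Br)cc(OC)cc1OCOC
F2 | step 9 | [2-bromo-4-methoxy-6-(methoxymethoxy)phenyl][2,6-bis(methoxymethoxy)-4-methylphenyl]methanol (racemic) | OC(c1c(Br)cc(OC)cc1OCOC)c1c(OCOC)cc(C)cc1OCOC
F3 | step 9 | [2-ethynyl-4-methoxy-6-(methoxymethoxy)phenyl][2,6-bis(methoxymethoxy)-4-methylphenyl]methanol (racemic) | OC(c1c(C#C)cc(OC)cc1OCOC)c1c(OCOC)cc(C)cc1OCOC
F4 | step 9 | methyl 2-[2-[[2-[[2,6-bis(methoxymethoxy)-4-methylphenyl](hydroxy)methyl]-5-methoxy-3-(methoxymethoxy)phenyl]ethynyl]-4-methoxy-6-(methoxymethoxy)phenoxy]-6-(methoxymethoxy)-4-methylbenzoate (racemic) | COC(=O)c1c(OCOC)cc(C)cc1Oc1c(OCOC)cc(OC)cc1C#Cc1cc(OC)cc(OCOC)c1C(O)c1c(OCOC)cc(C)cc1OCOC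
F5 | step 9 | methyl 2-[2-[(Z)-[3-[2,6-bis(methoxymethoxy)-4-methylphenyl]-6-methoxy-4-(methoxymethoxy)-2-benzofuran-1(3H)-ylidene]methyl]-4-methoxy-6-(methoxymethoxy)phenoxy]-6-(methoxymethoxy)-4-methylbenzoate (racemic) | COC(=O)c1c(OCOC)cc(C)cc1Oc1c(OCOC)cc(OC)cc1/C=C1\OC(c2c(OCOC)cc(C)cc2OCOC)c2c(OCOC)cc(OC)cc21
F6 | step 9 | methyl 2-[2-[2-[2-[[2,6-bis(methoxymethoxy)-4-methylphenyl](hydroxy)methyl]-5-methoxy-3-(methoxymethoxy)phenyl]-2-oxoethyl]-4-methoxy-6-(methoxymethoxy)phenoxy]-6-(methoxymethoxy)-4-methylbenzoate (racemic, open form of the lactol) | COC(=O)c1c(OCOC)cc(C)cc1Oc1c(OCOC)cc(OC)cc1CC(=O)c1cc(OC)cc(OCOC)c1C(O)c1c(OCOC)cc(C)cc1OCOC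
F7 | step 9 | methyl 2-[2-[2-[2-[2,6-bis(methoxymethoxy)-4-methylbenzoyl]-5-methoxy-3-(methoxymethoxy)phenyl]-2-oxoethyl]-4-methoxy-6-(methoxymethoxy)phenoxy]-6-(methoxymethoxy)-4-methylbenzoate | COC(=O)c1c(OCOC)cc(C)cc1Oc1c(OCOC)cc(OC)cc1CC(=O)c1cc(OC)cc(OCOC)c1C(=O)c1c(OCOC)cc(C)cc1OCOC
F8 | step 5 | 3-bromo-2-fluoro-5-methoxybenzaldehyde | COc1cc(Br)c(F)c(C=O)c1
F9 | step 8 | methyl 2-[2-ethynyl-4-methoxy-6-(methoxymethoxy)phenoxy]-6-(methoxymethoxy)-4-methylbenzoate | COC(=O)c1c(OCOC)cc(C)cc1Oc1c(C#C)cc(OC)cc1OCOC
F10 | step 8 | methyl 2-[4-methoxy-6-(methoxymethoxy)-2-[(triisopropylsilyloxy)ethynyl]phenoxy]-6-(methoxymethoxy)-4-methylbenzoate | COC(=O)c1c(OCOC)cc(C)cc1Oc1c(C#CO[Si](C(C)C)(C(C)C)C(C)C)cc(OC)cc1OCOC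
F11 | step 8 | methyl 2-[2-[1-[2,6-bis(methoxymethoxy)-4-methylphenyl]-1-hydroxy-5-methoxy-7-(methoxymethoxy)-3-(triisopropylsilyloxy)-1H-inden-2-yl]-4-methoxy-6-(methoxymethoxy)phenoxy]-6-(methoxymethoxy)-4-methylbenzoate (racemic, not isolated) | CC(C)[Si](OC1=C(c2cc(OC)cc(OCOC)c2Oc2cc(C)cc(OCOC)c2C(=O)OC)C(O)(c2c(OCOC)cc(C)cc2OCOC)c2c(OCOC)cc(OC)cc21)(C(C)C)C(C)C
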